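## Retrosynthetic overview

1. Numbering: C1 = ring CH bearing the side chain, C2=C3 = butenolide alkene (C2 carries the lactone CH2O, C3 the lactone C=O), C4/C5 = cyclopropane CH, C6 = CHMe, C7 = CH2, C8 = CHOH, C1′ = side-chain stereocentre. Target 28 ⇐ C8 ketone 27 (hydride) ⇐ primary alcohol 26 (acetylation).
2. Enabling feature: the C8 oxygen and the lactone carbonyl stand 1,5 across C1–C2=C3, the retron of a de Mayo reaction with an alkyne. The eight-membered ring is thus a cyclohexene (C3–C8) enlarged by the two alkyne carbons C1/C2, and the lactone O–CH2 on C2 is the tether. Hence 26 ⇐ propargyl ester silyl enol ether 24 by [2+2] photocycloaddition and retro-aldol fragmentation.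
3. 24 ⇐ enol triflate 10 + CO + propargylic alcohol 23 (Pd alkoxycarbonylation). 10 ⇐ cyclopropyl ketone 5 (Rubottom oxidation, triflation) ⇐ (S)-4-methylcyclohexenone 4 (Corey–Chaykovsky) ⇐ propanal + methyl vinyl ketone (organocatalytic Michael addition, aldol condensation).
4. 23 ⇐ acid 11 by auxiliary-controlled benzyloxymethylation (sets C1′), reduction, protecting-group exchange, and Corey–Fuchs reaction with formaldehyde trapping.
5. Ring order: six-membered carbocycle (step 2, consumed later) → cyclopropane (step 3) → γ-lactone and transient cyclobutene (step 16, first stage) → cyclooctene (step 16, second stage, last).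

Key step: step 16

Assumption: C1 of 26 (α to the C8 ketone, vinylogously α to the lactone) equilibrates in the fluoride/acetate buffer to the epimer of the target, in which C2 and the C1′ homoprenyl group are trans on the reversible five-membered C8 hemiketal of the side-chain hydroxyl.

## Route

Step 1
Reactants: 1 propanal; 2 methyl vinyl ketone (but-3-en-2-one)
Product: 3 (S)-2-methyl-5-oxohexanal
Conditions: (R)-2-(methoxydiphenylmethyl)pyrrolidine (5 mol%), ethyl 3,4-dihydroxybenzoate (20 mol%), neat, 4 °C
Reagents that add atoms: none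
Why: Enamine-catalysed asymmetric Michael addition of an aldehyde to an enone; the (R)-catalyst shields one face of the E-enamine, so the new C–C bond should set the (S) centre that becomes C6.

Step 2
Reactants: 3 (S)-2-methyl-5-oxohexanal
Product: 4 (S)-4-methylcyclohex-2-en-1-one
Conditions: LiOH, i-PrOH, rt
Reagents that add atoms: none
Why: Intramolecular aldol condensation (methyl ketone enolate onto the aldehyde, then dehydration) closes the six-membered ring; mild base and short contact should preserve the stereocentre, which ends up γ to the carbonyl.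

Step 3
Reactants: 4 (S)-4-methylcyclohex-2-en-1-one
Product: 5 (1R,5S,6R)-5-methylbicyclo[4.1.0]heptan-2-one
Conditions: Me3S(O)I, NaH, DMSO, rt
Reagents that add atoms: trimethylsulfoxonium iodide, C[S+](C)(C)=O.[I-]
Why: Corey–Chaykovsky cyclopropanation; the sulfoxonium ylide should add to the β-carbon anti to the neighbouring methyl group and close 3-exo-tet, giving the cis-fused cyclopropane trans to the methyl (C4 and C5 set relative to C6).

Step 4
Reactants: 5 (1R,5S,6R)-5-methylbicyclo[4.1.0]heptan-2-one
Product: 6 tert-butyldimethyl{[(1R,5S,6R)-5-methylbicyclo[4.1.0]hept-2-en-2-yl]oxy}silane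
Conditions: TBSOTf, Et3N, CH2Cl2, 0 °C
Reagents that add atoms: tert-butyldimethylsilyl triflate, CC(C)(C)[Si](C)(C)OS(=O)(=O)C(F)(F)F
Why: Soft enolisation and O-silylation; only the CH2 side can enolise because the other α-carbon is the cyclopropane bridgehead.

Step 5
Reactants: 6 silyl enol ether
Product: 8 (1R,5S,6R)-3-[(tert-butyldimethylsilyl)oxy]-5-methylbicyclo[4.1.0]heptan-2-one (both C3 epimers), via silyloxy epoxide 7 (not isolated)
Conditions: mCPBA, NaHCO3, CH2Cl2, 0 °C
Reagents that add atoms: meta-chloroperbenzoic acid, OOC(=O)c1cccc(Cl)c1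
Why: Rubottom oxidation (epoxidation of the silyl enol ether, then 1,4-silyl shift of the silyloxy epoxide) places the oxygen that becomes the C8 oxygen; the new centre is made planar again in step 6.

Step 6
Reactants: 8 α-silyloxy ketone
Product: 10 (1R,5S,6R)-3-[(tert-butyldimethylsilyl)oxy]-5-methylbicyclo[4.1.0]hept-2-en-2-yl trifluoromethanesulfonate, via potassium enediolate 9 (not isolated)
Conditions: KHMDS, THF, −78 °C; then Comins' reagent, −78 °C
Reagents that add atoms: N-(5-chloropyridin-2-yl)bis(trifluoromethanesulfonimide), FC(F)(F)S(=O)(=O)N(c1ccc(Cl)cn1)S(=O)(=O)C(F)(F)F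
Why: Enolate O-triflation; deprotonation can occur only at the oxygenated methine (the other α-position is the cyclopropane bridgehead), and trapping at −78 °C should precede silyl migration.

Step 7
Reactants: 11 6-methylhept-5-enoic acid; 12 (R)-4-benzyl-1,3-oxazolidin-2-one
Product: 14 (R)-4-benzyl-3-(6-methylhept-5-enoyl)-1,3-oxazolidin-2-one, via mixed pivalic anhydride 13 (not isolated)
Conditions: PivCl, Et3N, THF, −20 °C; then 12, LiCl, rt
Reagents that add atoms: none
Why: N-Acylation of the oxazolidinone through the mixed anhydride, the standard loading of the auxiliary.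

Step 8
Reactants: 14 N-acyl oxazolidinone
Product: 16 (R)-4-benzyl-3-[(S)-2-(benzyloxymethyl)-6-methylhept-5-enoyl]-1,3-oxazolidin-2-one, via chlorotitanium Z-enolate 15 (not isolated)
Conditions: TiCl4, i-Pr2NEt, CH2Cl2, 0 °C; then BnOCH2Cl, 0 °C
Reagents that add atoms: benzyl chloromethyl ether, ClCOCc1ccccc1
Why: Evans alkylation of the chelated Z-titanium enolate; the electrophile should enter anti to the benzyl group of the (R)-auxiliary and set the centre that becomes C1′.

Step 9
Reactants: 16 alkylated imide
Product: 17 (R)-2-[(benzyloxy)methyl]-6-methylhept-5-en-1-ol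
Conditions: LiBH4, MeOH (1 equiv), Et2O, 0 °C
Reagents that add atoms: none
Why: Reductive cleavage of the imide to the primary alcohol with recovery of the auxiliary; the stereocentre is not touched.

Step 10
Reactants: 17 alcohol
Product: 18 (S)-({2-[(benzyloxy)methyl]-6-methylhept-5-en-1-yl}oxy)(tert-butyl)dimethylsilane
Conditions: TBSCl, imidazole, DMF, rt
Reagents that add atoms: tert-butyldimethylsilyl chloride, CC(C)(C)[Si](C)(C)Cl
Why: Silylation of the primary alcohol; this oxygen later carries the acetate.

Step 11
Reactants: 18 benzyl silyl diether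
Product: 19 (S)-2-{[(tert-butyldimethylsilyl)oxy]methyl}-6-methylhept-5-en-1-ol
Conditions: Li, NH3(l), THF, −78 °C; then NH4Cl at −78 °C
Reagents that add atoms: none
Why: Dissolving-metal debenzylation, which spares the trisubstituted alkene and the silyl ether; the cold quench should prevent 1,5-silyl migration, which would racemise this pseudo-symmetric diol derivative.

Step 12
Reactants: 19 alcohol
Product: 20 (R)-2-{[(tert-butyldimethylsilyl)oxy]methyl}-6-methylhept-5-enal
Conditions: Dess–Martin periodinane, NaHCO3, CH2Cl2, 0 °C
Reagents that add atoms: none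
Why: Buffered, non-basic Dess–Martin oxidation; the α-branched aldehyde is used at once to avoid epimerisation.

Step 13
Reactants: 20 aldehyde
Product: 21 (S)-tert-butyl{[2-(2,2-dibromoethenyl)-6-methylhept-5-en-1-yl]oxy}dimethylsilane
Conditions: CBr4, PPh3, 2,6-lutidine, CH2Cl2, 0 °C
Reagents that add atoms: carbon tetrabromide, BrC(Br)(Br)Br
Why: Corey–Fuchs dibromo-olefination (Wittig type, neutral), so the α-centre should be kept.

Step 14
Reactants: 21 dibromoalkene
Product: 23 (S)-4-{[(tert-butyldimethylsilyl)oxy]methyl}-8-methylnon-7-en-2-yn-1-ol, via lithium acetylide 22 (not isolated)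
Conditions: n-BuLi (2.2 equiv), THF, −78 °C; then (CH2O)n, −78 °C → rt
Reagents that add atoms: paraformaldehyde (as formaldehyde), C=O
Why: Second stage of the Corey–Fuchs reaction (Br/Li exchange, 1,2-shift to the alkyne, deprotonation), followed by hydroxymethylation of the acetylide.

Step 15
Reactants: 10 enol triflate; 23 propargylic alcohol
Product: 24 (S)-4-{[(tert-butyldimethylsilyl)oxy]methyl}-8-methylnon-7-en-2-yn-1-yl (1R,5S,6R)-3-[(tert-butyldimethylsilyl)oxy]-5-methylbicyclo[4.1.0]hept-2-ene-2-carboxylate
Conditions: Pd(OAc)2 (10 mol%), dppf (12 mol%), CO (1 atm), i-Pr2NEt, DMF, 60 °C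
Reagents that add atoms: carbon monoxide, [C-]#[O+]
Why: Pd-catalysed alkoxycarbonylation of an enol triflate (oxidative addition, CO insertion, alcoholysis of the acyl-palladium); it joins the fragments and gives the silyl enol ether of the β-keto ester with fixed regiochemistry.

Step 16
Reactants: 24 propargyl β-silyloxy enoate
Product: 26 keto-butenolide with free CH2OH (C1 R, C4 R, C5 R, C6 S, C1′ S; C8 ketone), via cyclobutene photoadduct 25 (not isolated)
Conditions: hν (254 nm), degassed MeCN (5 mM), 0 °C; then TBAF (3 equiv), THF, 0 °C → rt; AcOH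
Reagents that add atoms: none
Why: Proposed new method: direct excitation of the β-silyloxy enoate (silyl enol ether of a cyclic β-keto ester, a carbocyclic relative of the tetronates) should give a triplet that adds to the tethered alkyne, first C3–C2 (5-exo-dig, rule of five, closing the γ-lactone) and then C8–C1 to cyclobutene 25; fluoride then frees the C8 alkoxide, whose retro-aldol (de Mayo/Grob-type) cleavage of the C3–C8 bond is driven by cyclobutene strain and gives the dienolate of the vinylogous β-keto lactone, protonated on acidification. The closest known reactions are the intramolecular de Mayo reaction and the dioxenone photocycloaddition–retro-aldol route to cyclooctanones, intramolecular enone–alkyne [2+2] photocycloadditions that give ring-fusion cyclobutenes, and tetronate [2+2] photocycloadditions; new is the combination of an ester tether, an alkyne and a carbocyclic silyloxy enoate. The lactone closes by 5-exo-dig bond formation at C3, whereas the eight-membered ring is not cyclised from a chain but arises by two-carbon enlargement of the cyclohexene when the shared C3–C8 bond of the bicyclo[4.2.0]octene is cut, which avoids the entropic and transannular cost of an 8-ring closure. C3 and C8 of 25 become sp2 again, so the face of the cycloaddition is irrelevant and both photoadducts converge; the one new stereocentre, C1, should be set by protonation of the dienolate under equilibrating conditions in the fluoride/acetate buffer, with C2 trans to the C1′ homoprenyl group. The step needs cycloaddition at the propargylic alkyne and not at the remote trisubstituted alkene (only the three-atom tether reaches C3/C8; dilute solution), straight rather than crossed regiochemistry (five-membered lactone), cleavage of C3–C8 rather than another cyclobutene bond (only this gives an ester-stabilised allyl anion), and the 2(5H)-furanone rather than the C1=C2 enone tautomer (tetrasubstituted alkene endocyclic to the lactone, conjugated to C=O and cyclopropane).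

Step 17
Reactants: 26 hydroxy keto-butenolide
Product: 27 C1′-acetoxymethyl keto-butenolide (C1 R, C4 R, C5 R, C6 S, C1′ S; C8 ketone)
Conditions: Ac2O, pyridine, CH2Cl2, 0 °C
Reagents that add atoms: acetic anhydride, CC(=O)OC(C)=O
Why: Acetylation of the only alcohol; without DMAP the weakly basic medium should not enolise C1.

Step 18
Reactants: 27 keto acetate
Product: 28 target CNP0267808.2 (C1 R, C4 R, C5 R, C6 S, C8 S, C1′ S)
Conditions: NaBH4, CeCl3·7H2O, MeOH, −78 °C
Reagents that add atoms: none
Why: Chemoselective 1,2-reduction under Luche conditions; hydride should attack the ketone face opposite to the C1 side chain (Felkin-type, peripheral attack), giving the C8 alcohol cis to the side chain while butenolide and acetate survive.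

## Compound list

1 | propanal | CCC=O | starting material
2 | methyl vinyl ketone (but-3-en-2-one) | CC(=O)C=C | starting material
3 | (S)-2-methyl-5-oxohexanal | O=C[C@@H](C)CCC(C)=O | intermediate
4 | (S)-4-methylcyclohex-2-en-1-one | O=C1C=C[C@@H](C)CC1 | intermediate
5 | (1R,5S,6R)-5-methylbicyclo[4.1.0]heptan-2-one (cyclopropane trans to methyl) | O=C1CC[C@H](C)[C@H]2C[C@@H]12 | intermediate
6 | tert-butyldimethyl{[(1R,5S,6R)-5-methylbicyclo[4.1.0]hept-2-en-2-yl]oxy}silane | CC(C)(C)[Si](C)(C)OC1=CC[C@H](C)[C@H]2C[C@@H]12 | intermediate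
7 | 2,3-epoxide of 6 (silyloxy epoxide, epoxide face not defined) | CC(C)(C)[Si](C)(C)OC12OC1C[C@H](C)[C@H]3C[C@@H]23 | intermediate (not isolated)
8 | (1R,5S,6R)-3-[(tert-butyldimethylsilyl)oxy]-5-methylbicyclo[4.1.0]heptan-2-one (both C3 epimers) | O=C1C(O[Si](C)(C)C(C)(C)C)C[C@H](C)[C@H]2C[C@@H]12 | intermediate
9 | potassium enediolate of 8 | [K+].[O-]C1=C(O[Si](C)(C)C(C)(C)C)C[C@H](C)[C@H]2C[C@@H]12 | intermediate (not isolated)
10 | (1R,5S,6R)-3-[(tert-butyldimethylsilyl)oxy]-5-methylbicyclo[4.1.0]hept-2-en-2-yl trifluoromethanesulfonate | FC(F)(F)S(=O)(=O)OC1=C(O[Si](C)(C)C(C)(C)C)C[C@H](C)[C@H]2C[C@@H]12 | intermediate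
11 | 6-methylhept-5-enoic acid | CC(C)=CCCCC(O)=O | starting material
12 | (R)-4-benzyl-1,3-oxazolidin-2-one | O=C1N[C@H](Cc2ccccc2)CO1 | starting material
13 | 6-methylhept-5-enoic pivalic anhydride | CC(C)=CCCCC(=O)OC(=O)C(C)(C)C | intermediate (not isolated)
14 | (R)-4-benzyl-3-(6-methylhept-5-enoyl)-1,3-oxazolidin-2-one | CC(C)=CCCCC(=O)N1[C@H](Cc2ccccc2)COC1=O | intermediate
15 | trichlorotitanium Z-enolate of 14 | CC(C)=CCC/C=C(\O[Ti](Cl)(Cl)Cl)N1[C@H](Cc2ccccc2)COC1=O | intermediate (not isolated)
16 | (R)-4-benzyl-3-[(S)-2-(benzyloxymethyl)-6-methylhept-5-enoyl]-1,3-oxazolidin-2-one | CC(C)=CCC[C@@H](COCc1ccccc1)C(=O)N1[C@H](Cc2ccccc2)COC1=O | intermediate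
17 | (R)-2-[(benzyloxy)methyl]-6-methylhept-5-en-1-ol | OC[C@@H](CCC=C(C)C)COCc1ccccc1 | intermediate
18 | (S)-({2-[(benzyloxy)methyl]-6-methylhept-5-en-1-yl}oxy)(tert-butyl)dimethylsilane | CC(C)(C)[Si](C)(C)OC[C@@H](CCC=C(C)C)COCc1ccccc1 | intermediate
19 | (S)-2-{[(tert-butyldimethylsilyl)oxy]methyl}-6-methylhept-5-en-1-ol | CC(C)(C)[Si](C)(C)OC[C@@H](CCC=C(C)C)CO | intermediate
20 | (R)-2-{[(tert-butyldimethylsilyl)oxy]methyl}-6-methylhept-5-enal | CC(C)(C)[Si](C)(C)OC[C@@H](CCC=C(C)C)C=O | intermediate
21 | (S)-tert-butyl{[2-(2,2-dibromoethenyl)-6-methylhept-5-en-1-yl]oxy}dimethylsilane | CC(C)(C)[Si](C)(C)OC[C@@H](CCC=C(C)C)C=C(Br)Br | intermediate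
22 | lithium (S)-3-{[(tert-butyldimethylsilyl)oxy]methyl}-7-methyloct-6-en-1-yn-1-ide | [Li]C#C[C@H](CCC=C(C)C)CO[Si](C)(C)C(C)(C)C | intermediate (not isolated)
23 | (S)-4-{[(tert-butyldimethylsilyl)oxy]methyl}-8-methylnon-7-en-2-yn-1-ol | CC(C)(C)[Si](C)(C)OC[C@@H](CCC=C(C)C)C#CCO | intermediate
24 | propargyl ester of the silyl enol ether of the bicyclic β-keto acid (ester of 23 with the 2-carboxylic acid derived from 10) | CC(C)(C)[Si](C)(C)OC[C@@H](CCC=C(C)C)C#CCOC(=O)C1=C(O[Si](C)(C)C(C)(C)C)C[C@H](C)[C@H]2C[C@@H]12 | intermediate
25 | cyclobutene photoadduct (γ-lactone/cyclobutene/cyclohexane/cyclopropane tetracycle; C3–C2 and C8–C1 bonds cis, drawn anti to the cyclopropane CH2; the other face converges) | CC(C)(C)[Si](C)(C)OC[C@@H](CCC=C(C)C)C1=C2COC(=O)[C@@]23[C@@H]4C[C@@H]4[C@@H](C)C[C@@]13O[Si](C)(C)C(C)(C)C | intermediate (not isolated)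
26 | tricyclic keto-butenolide with C1′ CH2OH (cyclooctene fused to butenolide at C2=C3 and to cyclopropane at C4–C5; C8 ketone) | OC[C@@H](CCC=C(C)C)[C@@H]1C2=C(C(=O)OC2)[C@@H]2C[C@@H]2[C@@H](C)CC1=O | intermediate
27 | acetate of 26 (C1′ CH2OAc, C8 ketone) | CC(=O)OC[C@@H](CCC=C(C)C)[C@@H]1C2=C(C(=O)OC2)[C@@H]2C[C@@H]2[C@@H](C)CC1=O | intermediate
28 | CNP0267808.2 | CC(=O)OC[C@@H](CCC=C(C)C)[C@@H]1C2=C(C(=O)OC2)[C@@H]2C[C@@H]2[C@@H](C)C[C@@H]1O | target

## Step count and risks

Total step count: 18. Longest linear sequence: 12 steps (steps 7–18, from acid 11); the ring branch (steps 1–6) joins at step 15.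

Steps most likely to fail:

1. Step 16 (Proposed new method). The excited enoate may decay unproductively because the propargyl ester rests in its s-trans (Z) rotamer, from which the alkyne cannot reach C3. The triplet, with radical character at C3 next to the cyclopropane, may open the three-membered ring, and the strained cyclobutene may undergo secondary photolysis. The fallback uses known reaction types, sets out from 24 and comes back at 26. HF·pyridine (THF, 0 °C) removes both silyl groups to give the propargyl β-keto ester F1. Mn(OAc)3·2H2O in ethanol then effects the oxidative radical cyclisation of the β-keto ester onto the alkyne (5-exo-dig, vinyl radical quenched by hydrogen abstraction from the solvent; a ground-state radical can wait for the reactive ester rotamer) to give the spiro β-alkylidene γ-lactone F2, an α-quaternary β,γ-unsaturated ketone. Direct irradiation at 300 nm (n→π*) then brings about the photochemical 1,3-acyl shift (α-cleavage, recombination at the far allyl terminus), the classical two-carbon enlargement of 2-alkenylcycloalkanones, and equilibration with Et3N delivers 26; the eight-membered ring is again formed last.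

2. Step 6. A 1,4 O→O silyl migration within the cis-enediolate before triflation would scramble which oxygen carries the triflate and so place the ester on the wrong carbon. The fallback introduces the oxygen after the carboxyl carbon, so no enediolate occurs; it sets out from 5 and comes back at 24. KHMDS and Comins' reagent give the enol triflate F3; Pd(OAc)2/dppf, CO, MeOH and Et3N give the methyl enoate F4; copper-catalysed conjugate borylation (CuCl, DPEphos, NaOt-Bu, B2pin2, MeOH) and NaBO3 oxidation give the β-hydroxy ester F5; Dess–Martin oxidation gives the methyl β-keto ester F6; DMAP-catalysed transesterification with 23 (toluene, reflux) gives the propargyl β-keto ester F7; TBSOTf and Et3N then give 24.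

3. Step 18. Poor facial selectivity of hydride delivery to the medium-ring ketone, or epimerisation at C1 before reduction, would give the wrong C8 configuration. The fallback sets out from 27 and comes back at 28. If reduction gives mainly the C8-epimeric alcohol F8, Mitsunobu inversion with chloroacetic acid (PPh3, DIAD, toluene) gives the chloroacetate F9 of target configuration, and thiourea with NaHCO3 in EtOH removes the chloroacetyl group selectively beside the acetate and butenolide to give 28.

## Further compounds

F1 | step 16 | propargyl β-keto ester with free CH2OH (C2 of the bicycle epimerisable) | OC[C@@H](CCC=C(C)C)C#CCOC(=O)C1C(=O)C[C@H](C)[C@H]2C[C@@H]12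
F2 | step 16 | spiro β-alkylidene γ-lactone (spiro centre and alkene geometry as mixtures) | OC[C@@H](CCC=C(C)C)C=C1COC(=O)C12C(=O)C[C@H](C)[C@H]3C[C@@H]23
F3 | step 6 | (1R,5S,6R)-5-methylbicyclo[4.1.0]hept-2-en-2-yl trifluoromethanesulfonate | FC(F)(F)S(=O)(=O)OC1=CC[C@H](C)[C@H]2C[C@@H]12
F4 | step 6 | methyl (1R,5S,6R)-5-methylbicyclo[4.1.0]hept-2-ene-2-carboxylate | COC(=O)C1=CC[C@H](C)[C@H]2C[C@@H]12
F5 | step 6 | methyl 3-hydroxy-5-methylbicyclo[4.1.0]heptane-2-carboxylate (C2/C3 as mixtures) | COC(=O)C1C(O)C[C@H](C)[C@H]2C[C@@H]12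
F6 | step 6 | methyl 5-methyl-3-oxobicyclo[4.1.0]heptane-2-carboxylate | COC(=O)C1C(=O)C[C@H](C)[C@H]2C[C@@H]12
F7 | step 6 | β-keto ester of 23 (silyl ether on the side chain) | CC(C)(C)[Si](C)(C)OC[C@@H](CCC=C(C)C)C#CCOC(=O)C1C(=O)C[C@H](C)[C@H]2C[C@@H]12
F8 | step 18 | C8 epimer of 28 | CC(=O)OC[C@@H](CCC=C(C)C)[C@@H]1C2=C(C(=O)OC2)[C@@H]2C[C@@H]2[C@@H](C)C[C@H]1O
F9 | step 18 | C8 chloroacetate of 28 | CC(=O)OC[C@@H](CCC=C(C)C)[C@@H]1C2=C(C(=O)OC2)[C@@H]2C[C@@H]2[C@@H](C)C[C@@H]1OC(=O)CCl
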